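The ratio of partner charges between this flask and the winter run, 0.667, poses the question: does the rate of target formation follow that ratio or not?

- winter: solid substrate 20 mM; partner 45 mM; run made earlier
- flask: solid substrate 20 mM; partner 30.0 mM; time 15 h

winter run (percent of the solid substrate charged)

| time / h | target / % | solid product / % |
|---|---|---|
| 0.500 | 1.9 | 1.0 |
| 1.00 | 4.4 | 0.1 |
| 1.50 | 6.9 | 0.2 |
| 2.00 | 8.4 | 0.4 |
| 2.50 | 10.7 | 0 |
| 3.00 | 12.8 | 0 |

(standard deviation of a reading: 0.5 percentage points)

1. how much target and solid product together there is at 15 h, in percent of the solid substrate charged
2. concentration of dissolved substrate in solution at 15 h, in percent of saturation

- percentages count the solid substrate that a species holds: one side product counts as two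
- target is meant together with its solid product
- solid, in amounts per volume of the solution: solid substrate, solid product
- steps thought possible: solid product <-> target; dissolved substrate + partner -> target; 2 dissolved substrate -> side product; solid substrate <-> dissolved substrate
- at the start none of the solid substrate is in solution
- dissolved substrate means what is dissolved; the solid is not counted in it

The winter run climbs nearly in a straight line, so we read from its last reading, scatter included, the feed rate, the concentration of target and solid product made per hour: 0.853 mM/h.

We can reckon two extreme versions of this flask in the head. If dissolution is fast, dissolved substrate stays frozen at saturation and the rate goes with partner, so scaling the feed rate by the ratio gives 42.7% at 15 h, less whatever the fall of partner takes off. If dissolution is the rate-limiting step, dissolved substrate is caught as it arrives and sits at a low steady level. Target then forms at the feed rate at either partner charge, giving 64.0%, and at that rate the solid lasts 23.4 h, longer than the flask runs. We expect this flask between these figures, since less partner lets dissolved substrate rise and so softens the loss of rate. The winter run has a single partner charge, so the choice is our judgement: we commit to the upper figure, with dissolved substrate far below saturation.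

The forecast, holding that “dissolution is fast”, gives 38% and 95% of saturation, which differs from our reckoning.

The flask gives 63.0%, with dissolved substrate at 0.802% of saturation. At 7.49 h in this flask dissolved substrate is made 1.00 times as fast as it is used, which is the steady level of our upper extreme. The feed rate gives 32.0% at 7.50 h, and the flask holds 31.5% then.

    solid product ⇌ target, rate k1*(cs1 - [target]) while solid is left; crystals form when [target] > cs1 (solubility = 8.40 mM, k = 8.75 /h)
    dissolved substrate + partner → target (k = 498 /M/h)
    2 dissolved substrate → side product (k = 789 /M/h)
    solid substrate ⇌ dissolved substrate, rate k4*(cs4 - [dissolved substrate]) while solid is left; crystals form when [dissolved substrate] > cs4 (solubility = 12.0 mM, k = 0.0717 /h)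

The same flask read at 6.0 h gets 25.6% from the feed rate, and the computed result is 25.2%.

The numbers in the tables come from a simulation with constants of no real substance, and the scatter is random.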